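## Retrosynthetic overview

1. The target comes from the racemic C2-symmetric trans,trans-biflavanone by separation of its diastereomeric bis[(1S)-camphanates]; the 7- and 7''-OH groups are carried as silyl ethers until then.
2. Both rings C are closed together by a double 6-endo oxa-Michael addition (thermodynamic, 2,3-trans in each ring) of a 2,3-bis(4-methoxybenzylidene)-1,4-diaryl-1,4-diketone.
3. Key disconnection: C2–C3 and C2''–C3'' are made by a double intermolecular lithium-enolate aldol addition of a 1,4-diarylbutane-1,4-dione to two molecules of 4-methoxybenzaldehyde, followed by dehydration.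
4. The 1,4-diketone comes from two molecules of a 2,6-dimethoxy-4-silyloxyphenyllithium (from 3,5-dimethoxyphenol) and the succinic bis-Weinreb amide; the C3–C3'' bond is bought with the succinyl unit.
5. Ring order: rings A and B are bought as arenes; the two rings C form in step 8; no other ring is built.

Assumption: the SMILES is read as (2S,3R,2''S,3''R), i.e. both pyranone rings 2,3-trans and the molecule C2-symmetric; simple reagents (silyl and acyl chlorides, bases, solvents) are bought.

## Route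

Step 1
Reactants: 1 3,5-dimethoxyphenol
Product: 2 (3,5-dimethoxyphenoxy)triisopropylsilane
Conditions: iPr3SiCl (1.1 equiv), imidazole, DMF, rt
Reagents that add atoms: chlorotriisopropylsilane, CC(C)[Si](Cl)(C(C)C)C(C)C
Why: O-silylation of the phenol installs a bulky, base-stable, non-coordinating group that later leaves the position between the two methoxy groups as the only good lithiation site.

Step 2
Reactants: 3 succinyl chloride
Product: 4 N1,N4-dimethoxy-N1,N4-dimethylbutanediamide
Conditions: MeNH(OMe)·HCl (2.2 equiv), pyridine (4.5 equiv), CH2Cl2, 0 °C to rt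
Reagents that add atoms: N,O-dimethylhydroxylamine hydrochloride, CNOC.Cl
Why: Weinreb amide formation by acyl substitution on both acid chloride groups (two amine units are taken up) gives a four-carbon bis-acylating agent that stops cleanly at the ketone stage.

Step 3
Reactants: 2 (3,5-dimethoxyphenoxy)triisopropylsilane (two molecules enter the product); 4 N1,N4-dimethoxy-N1,N4-dimethylbutanediamide
Product: 6 tetramethoxy diketone 1,4-bis[2,6-dimethoxy-4-(triisopropylsilyloxy)phenyl]butane-1,4-dione, via aryllithium 5 (not isolated)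
Conditions: 2 (2.3 equiv), n-BuLi (2.3 equiv), TMEDA, THF, 0 °C to rt; then 4 (1.0 equiv), −78 to 0 °C; aq. NH4Cl
Reagents that add atoms: (3,5-dimethoxyphenoxy)triisopropylsilane (second equivalent of 2), COc1cc(O[Si](C(C)C)(C(C)C)C(C)C)cc(OC)c1
Why: Directed ortho-metalation occurs between the two methoxy groups, and the Weinreb ketone synthesis then lets one aryllithium add at each amide group of 4 without over-addition, because each tetrahedral lithium chelate survives until work-up.

Step 4
Reactants: 6 1,4-bis[2,6-dimethoxy-4-(triisopropylsilyloxy)phenyl]butane-1,4-dione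
Product: 7 bis-phenol diketone 1,4-bis[2-hydroxy-6-methoxy-4-(triisopropylsilyloxy)phenyl]butane-1,4-dione
Conditions: BCl3 (2.4 equiv), CH2Cl2, −78 to 0 °C; aq. NaHCO3
Reagents that add atoms: none
Why: Chelation-controlled Lewis-acid ether cleavage removes exactly one methyl group ortho to each carbonyl, because the resulting aryloxyboron chelate deactivates the second ortho methoxy group; the low temperature keeps the 1,4-diketone from closing to a furan.

Step 5
Reactants: 7 1,4-bis[2-hydroxy-6-methoxy-4-(triisopropylsilyloxy)phenyl]butane-1,4-dione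
Product: 8 bis-MOM diketone 1,4-bis[2-methoxy-6-(methoxymethoxy)-4-(triisopropylsilyloxy)phenyl]butane-1,4-dione
Conditions: NaH (2.2 equiv), MOMCl (2.5 equiv), THF–DMF, 0 °C
Reagents that add atoms: chloromethyl methyl ether, COCCl
Why: Williamson-type O-alkylation of the two phenoxides (far more acidic than the ketone α-positions) masks the hydroxyls that will later close rings C, with a group that cannot migrate to an enolate.

Step 6
Reactants: 8 1,4-bis[2-methoxy-6-(methoxymethoxy)-4-(triisopropylsilyloxy)phenyl]butane-1,4-dione; 9 4-methoxybenzaldehyde (two molecules enter the product)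
Product: 11 bis-aldol 2,3-bis[hydroxy(4-methoxyphenyl)methyl]-1,4-bis[2-methoxy-6-(methoxymethoxy)-4-(triisopropylsilyloxy)phenyl]butane-1,4-dione (diastereomer mixture), via dilithium bis-enolate 10 (not isolated)
Conditions: LiN(iPr)2 (2.3 equiv), THF, −78 °C; then 9 (2.6 equiv), −78 °C; AcOH, −78 °C
Reagents that add atoms: 4-methoxybenzaldehyde (second equivalent of 9), COc1ccc(C=O)cc1
Why: The double intermolecular lithium-enolate aldol addition, one non-enolizable aldehyde molecule at each α-carbon, forms both C2–C3 bonds at low temperature, and the four new stereocenters need no control because they are erased or re-set in steps 7 and 8.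

Step 7
Reactants: 11 bis-aldol (diastereomer mixture)
Product: 13 bis-enone (2E,3E)-2,3-bis(4-methoxybenzylidene)-1,4-bis[2-methoxy-6-(methoxymethoxy)-4-(triisopropylsilyloxy)phenyl]butane-1,4-dione, via bis-mesylate 12 (not isolated)
Conditions: MsCl (2.5 equiv), Et3N, CH2Cl2, 0 °C; then DBU (3 equiv), 0 °C to rt
Reagents that add atoms: none
Why: Mesylation followed by E1cB elimination of the electron-rich benzylic sulfonates completes the aldol condensation under non-acidic conditions, giving the conjugated E,E geometry.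

Step 8
Reactants: 13 bis-enone
Product: 15 racemic trans,trans C2-symmetric 7,7''-bis-O-triisopropylsilyl-4',4''',5,5''-tetra-O-methylchamaejasmin, via bis-chalcone diphenol 14 (not isolated)
Conditions: 2 M aq. HCl, MeOH–THF, 45 °C; work-up; then NaOAc, EtOH, 78 °C; SiO2 chromatography
Reagents that add atoms: none
Why: Acetal methanolysis frees the two ortho phenols, which close both rings C by intramolecular oxa-Michael addition; reversible ring closure and C3 enolization place the aryl and C3 substituents trans-diequatorial in each ring, and the meso (2S,3R,2''R,3''S) diastereomer formed alongside is removed on silica and can be re-equilibrated.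

Step 9
Reactants: 15 racemic bis-silyl biflavanone
Product: 16 racemic 4',4''',5,5''-tetramethylchamaejasmin
Conditions: Bu4NF, AcOH (1:1, 2.5 equiv each), THF, 0 °C
Reagents that add atoms: none
Why: Fluoride-mediated desilylation of the aryl silyl ethers is fast, and the acetic acid buffer prevents the phenoxide-induced retro-oxa-Michael opening that would scramble the four stereocenters.

Step 10
Reactants: 16 racemic 4',4''',5,5''-tetramethylchamaejasmin
Product: 17 (2S,3R,2''S,3''R)-4',4''',5,5''-tetramethylchamaejasmin 7,7''-bis[(1S,4R)-camphanate]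
Conditions: (1S)-(−)-camphanic chloride (2.4 equiv), Et3N, DMAP (cat.), CH2Cl2, 0 °C; SiO2 chromatography, then crystallization
Reagents that add atoms: (1S)-(−)-camphanic chloride, O=C(Cl)[C@@]12CC[C@@](C)(C(=O)O1)C2(C)C
Why: Esterification of both phenols with an enantiopure, non-epimerizable acid chloride is a classical resolution through covalent diastereomers; the (2S,3R,2''S,3''R) bis-ester is separated from the one derived from the enantiomer and its configuration assigned by X-ray analysis against the known camphanoyl centers.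

Step 11
Reactants: 17 bis-camphanate
Product: 18 4',4''',5,5''-tetramethylchamaejasmin, (2S,3R,2''S,3''R)
Conditions: n-PrNH2 (2.5 equiv), THF, 0 °C; pH 5 buffer work-up
Reagents that add atoms: none
Why: Aminolysis of the activated aryl esters (the 7-oxygen is para to the ring carbonyl) is fast at 0 °C and too mild to enolize C3 or open ring C, so all four stereocenters are retained.

## Compound list

1 | 3,5-dimethoxyphenol | COc1cc(O)cc(OC)c1 | starting material
2 | (3,5-dimethoxyphenoxy)triisopropylsilane | COc1cc(O[Si](C(C)C)(C(C)C)C(C)C)cc(OC)c1 | intermediate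
3 | succinyl chloride (butanedioyl dichloride) | O=C(Cl)CCC(=O)Cl | starting material
4 | N1,N4-dimethoxy-N1,N4-dimethylbutanediamide | CON(C)C(=O)CCC(=O)N(C)OC | intermediate
5 | [2,6-dimethoxy-4-(triisopropylsilyloxy)phenyl]lithium | [Li]c1c(OC)cc(O[Si](C(C)C)(C(C)C)C(C)C)cc1OC | intermediate
6 | 1,4-bis[2,6-dimethoxy-4-(triisopropylsilyloxy)phenyl]butane-1,4-dione | COc1cc(O[Si](C(C)C)(C(C)C)C(C)C)cc(OC)c1C(=O)CCC(=O)c1c(OC)cc(O[Si](C(C)C)(C(C)C)C(C)C)cc1OC | intermediate
7 | 1,4-bis[2-hydroxy-6-methoxy-4-(triisopropylsilyloxy)phenyl]butane-1,4-dione | COc1cc(O[Si](C(C)C)(C(C)C)C(C)C)cc(O)c1C(=O)CCC(=O)c1c(O)cc(O[Si](C(C)C)(C(C)C)C(C)C)cc1OC | intermediate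
8 | 1,4-bis[2-methoxy-6-(methoxymethoxy)-4-(triisopropylsilyloxy)phenyl]butane-1,4-dione | COc1cc(O[Si](C(C)C)(C(C)C)C(C)C)cc(OCOC)c1C(=O)CCC(=O)c1c(OCOC)cc(O[Si](C(C)C)(C(C)C)C(C)C)cc1OC | intermediate
9 | 4-methoxybenzaldehyde | COc1ccc(C=O)cc1 | starting material
10 | dilithium (1Z,3Z)-1,4-bis[2-methoxy-6-(methoxymethoxy)-4-(triisopropylsilyloxy)phenyl]buta-1,3-diene-1,4-bis(olate) | [Li]O/C(=C\C=C(/O[Li])c1c(OCOC)cc(O[Si](C(C)C)(C(C)C)C(C)C)cc1OC)c1c(OCOC)cc(O[Si](C(C)C)(C(C)C)C(C)C)cc1OC | intermediate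
11 | 2,3-bis[hydroxy(4-methoxyphenyl)methyl]-1,4-bis[2-methoxy-6-(methoxymethoxy)-4-(triisopropylsilyloxy)phenyl]butane-1,4-dione (diastereomer mixture, no configuration defined) | COc1ccc(C(O)C(C(=O)c2c(OCOC)cc(O[Si](C(C)C)(C(C)C)C(C)C)cc2OC)C(C(O)c2ccc(OC)cc2)C(=O)c2c(OCOC)cc(O[Si](C(C)C)(C(C)C)C(C)C)cc2OC)cc1 | intermediate
12 | bis(methanesulfonate) of 11 (diastereomer mixture) | COc1ccc(C(OS(C)(=O)=O)C(C(=O)c2c(OCOC)cc(O[Si](C(C)C)(C(C)C)C(C)C)cc2OC)C(C(OS(C)(=O)=O)c2ccc(OC)cc2)C(=O)c2c(OCOC)cc(O[Si](C(C)C)(C(C)C)C(C)C)cc2OC)cc1 | intermediate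
13 | (2E,3E)-2,3-bis(4-methoxybenzylidene)-1,4-bis[2-methoxy-6-(methoxymethoxy)-4-(triisopropylsilyloxy)phenyl]butane-1,4-dione | O=C(c1c(OCOC)cc(O[Si](C(C)C)(C(C)C)C(C)C)cc1OC)/C(=C/c1ccc(OC)cc1)C(=C/c1ccc(OC)cc1)\C(=O)c1c(OCOC)cc(O[Si](C(C)C)(C(C)C)C(C)C)cc1OC | intermediate
14 | (2E,3E)-1,4-bis[2-hydroxy-6-methoxy-4-(triisopropylsilyloxy)phenyl]-2,3-bis(4-methoxybenzylidene)butane-1,4-dione | O=C(c1c(O)cc(O[Si](C(C)C)(C(C)C)C(C)C)cc1OC)/C(=C/c1ccc(OC)cc1)C(=C/c1ccc(OC)cc1)\C(=O)c1c(O)cc(O[Si](C(C)C)(C(C)C)C(C)C)cc1OC | intermediate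
15 | racemic 7,7''-bis-O-triisopropylsilyl-4',4''',5,5''-tetra-O-methylchamaejasmin, (2S,3R,2''S,3''R) and (2R,3S,2''R,3''S) 1:1, written as both enantiomers | COc1ccc([C@H]2Oc3cc(O[Si](C(C)C)(C(C)C)C(C)C)cc(OC)c3C(=O)[C@@H]2[C@H]2C(=O)c3c(OC)cc(O[Si](C(C)C)(C(C)C)C(C)C)cc3O[C@@H]2c2ccc(OC)cc2)cc1.COc1ccc([C@@H]2Oc3cc(O[Si](C(C)C)(C(C)C)C(C)C)cc(OC)c3C(=O)[C@H]2[C@@H]2C(=O)c3c(OC)cc(O[Si](C(C)C)(C(C)C)C(C)C)cc3O[C@H]2c2ccc(OC)cc2)cc1 | intermediate
16 | racemic 4',4''',5,5''-tetramethylchamaejasmin, written as both enantiomers | COc1ccc([C@H]2Oc3cc(O)cc(OC)c3C(=O)[C@@H]2[C@H]2C(=O)c3c(OC)cc(O)cc3O[C@@H]2c2ccc(OC)cc2)cc1.COc1ccc([C@@H]2Oc3cc(O)cc(OC)c3C(=O)[C@H]2[C@@H]2C(=O)c3c(OC)cc(O)cc3O[C@H]2c2ccc(OC)cc2)cc1 | intermediate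
17 | (2S,3R,2''S,3''R)-4',4''',5,5''-tetramethylchamaejasmin 7,7''-bis[(1S,4R)-camphanate] | COc1ccc([C@H]2Oc3cc(OC(=O)[C@@]45CC[C@@](C)(C(=O)O4)C5(C)C)cc(OC)c3C(=O)[C@@H]2[C@H]2C(=O)c3c(OC)cc(OC(=O)[C@@]45CC[C@@](C)(C(=O)O4)C5(C)C)cc3O[C@@H]2c2ccc(OC)cc2)cc1 | intermediate
18 | 4',4''',5,5''-tetramethylchamaejasmin, (2S,3R,2''S,3''R) | COc1ccc([C@H]2Oc3cc(O)cc(OC)c3C(=O)[C@@H]2[C@H]2C(=O)c3c(OC)cc(O)cc3O[C@@H]2c2ccc(OC)cc2)cc1 | target

## Step count and risks

Total step count: 11. Longest linear sequence: 10 steps (1 to 18 through steps 1 and 3–11); step 2 is a one-step side branch.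

Three steps most likely to fail:

Step 6 (double lithium aldol). The hindered 1,4-diketone may not give the bis-enolate cleanly, or the aldolates may revert. The fallback sets out from 8: condensation with tert-butoxybis(dimethylamino)methane in toluene at 90 °C gives the bis(enaminone) (2E,3E)-2,3-bis[(dimethylamino)methylidene]-1,4-bis[2-methoxy-6-(methoxymethoxy)-4-(triisopropylsilyloxy)phenyl]butane-1,4-dione F1. Treatment with 4-MeOC6H4MgBr (two equivalents are taken up) in THF (−20 °C to rt) then runs as a Benary reaction: 1,4-addition to each vinylogous amide, favoured because the carbonyls are shielded by two ortho substituents, followed by loss of dimethylamine. This comes back to the route at 13 and bypasses 11 and 12.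

Step 8 (deprotection and double ring closure). The crowded bis-enone may cyclize incompletely or drift by 1,3-hydrogen shift, and the ratio of the C2-symmetric pair to the meso isomer is not controlled, so the yield of 15 may be low. The fallback sets out from 7: N,N-dimethylformamide dimethyl acetal in toluene at 100 °C gives the bis(enaminone) (2E,3E)-2,3-bis[(dimethylamino)methylidene]-1,4-bis[2-hydroxy-6-methoxy-4-(triisopropylsilyloxy)phenyl]butane-1,4-dione F2. Warming with AcOH closes both pyranone rings with loss of dimethylamine to the bichromone 5,5'-dimethoxy-7,7'-bis(triisopropylsilyloxy)-[3,3'-bichromene]-4,4'-dione F3. Copper-mediated 1,4-addition of 4-MeOC6H4MgBr (CuBr·SMe2, Me3SiCl, THF, −78 to −30 °C) gives the bis(enol silane) 5,5'-dimethoxy-2,2'-bis(4-methoxyphenyl)-4,4'-bis(trimethylsilyloxy)-7,7'-bis(triisopropylsilyloxy)-2H,2'H-3,3'-bichromene F4. Cold dilute acid hydrolysis, NaOAc/EtOH equilibration of C3 and C3'' to trans, and chromatographic removal of the meso isomer come back to the route at 15. This route also gives a racemic, meso-containing mixture; it only replaces the ring-closure chemistry.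

Step 10 (resolution). The two bis-camphanates may not separate on silica or by crystallization. The fallback sets out from 16: direct preparative supercritical-fluid chromatography on an amylose tris(3,5-dimethylphenylcarbamate) stationary phase (CO2/MeOH), with the (2S,3R,2''S,3''R) enantiomer assigned by electronic circular dichroism, comes back to the route at 18 and skips 17; it makes no new compound (none F0).

## Further compounds

F1 | step 6 | (2E,3E)-2,3-bis[(dimethylamino)methylidene]-1,4-bis[2-methoxy-6-(methoxymethoxy)-4-(triisopropylsilyloxy)phenyl]butane-1,4-dione | CN(C)/C=C(/C(=O)c1c(OCOC)cc(O[Si](C(C)C)(C(C)C)C(C)C)cc1OC)C(=C/N(C)C)\C(=O)c1c(OCOC)cc(O[Si](C(C)C)(C(C)C)C(C)C)cc1OC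
F2 | step 8 | (2E,3E)-2,3-bis[(dimethylamino)methylidene]-1,4-bis[2-hydroxy-6-methoxy-4-(triisopropylsilyloxy)phenyl]butane-1,4-dione | CN(C)/C=C(/C(=O)c1c(O)cc(O[Si](C(C)C)(C(C)C)C(C)C)cc1OC)C(=C/N(C)C)\C(=O)c1c(O)cc(O[Si](C(C)C)(C(C)C)C(C)C)cc1OC
F3 | step 8 | 5,5'-dimethoxy-7,7'-bis(triisopropylsilyloxy)-[3,3'-bichromene]-4,4'-dione | COc1cc(O[Si](C(C)C)(C(C)C)C(C)C)cc2occ(-c3coc4cc(O[Si](C(C)C)(C(C)C)C(C)C)cc(OC)c4c3=O)c(=O)c12
F4 | step 8 | 5,5'-dimethoxy-2,2'-bis(4-methoxyphenyl)-4,4'-bis(trimethylsilyloxy)-7,7'-bis(triisopropylsilyloxy)-2H,2'H-3,3'-bichromene (mixture of C2 epimers, no configuration defined) | COc1ccc(C2Oc3cc(O[Si](C(C)C)(C(C)C)C(C)C)cc(OC)c3C(O[Si](C)(C)C)=C2C2=C(O[Si](C)(C)C)c3c(OC)cc(O[Si](C(C)C)(C(C)C)C(C)C)cc3OC2c2ccc(OC)cc2)cc1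
F0 | step 10 | none | none
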